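## Retrosynthetic overview

1. Locants: unprimed = 5,7-dihydroxy lactone half, primed = 5',6',7',8'-tetrahydroxy half. Endgame: 32 ⇐ perbenzylated 6,8-dibromo bis-lactone 31 (one hydrogenolysis) ⇐ lactol 30 ⇐ 2'-phenylthio chroman 29, with C2' carried one oxidation level low.
2. Key disconnection: C2'–C3' and C4'–C4a' of 29 are made in one cationic [4+2] (a thionium variant of the oxa-Povarov reaction). The partners are the Z-styryl lactone 15 and the α-aryloxy thionium ion 28 made from sulfoxide 27.
3. Enabling feature: the primed benzo ring carries five oxygens and one single free carbon (C4a') ortho to O1'. C4a'=C8a'–O1'–C2'(+) is therefore a cationic 2-oxadiene with only one way to close. C4' bears a 4-oxygenated phenyl ring, so C3'=C4' is a styrene polarised to bond at C3' and pass the charge to C4'.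
4. Stereo relay: C3/C4 (cis) are set by one isothiourea-catalysed o-quinone methide [4+2] (7 + 10 → 14). E→Z photoisomerisation (15) then lets the alkene geometry give the 3',4'-cis pair and A(1,3) strain at C3 choose the face.
5. Ring order: unprimed lactone ring (step 6), then primed pyran ring (step 15). The arene pieces come from 2,4,6- and 2,3,4-trihydroxybenzaldehyde.

Key step: step 15

Assumption 1: the (2R,3S) enantiomer of HyperBTM is assigned to the 4R series by analogy with its Michael addition–lactonisations. If the sense is opposite, the equally commercial (2S,3R) catalyst is used.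
Assumption 2: C2' in 29 and 30 and the sulfur atom in 27 are inconsequential stereocentres (mixtures) and are left unmarked in the SMILES.

## Route

Step 1
Reactants: 1 2,4,6-trihydroxybenzaldehyde
Product: 2 2,4-bis(benzyloxy)-6-hydroxybenzaldehyde
Conditions: BnBr (2.0 equiv), K2CO3, DMF, rt
Reagents that add atoms: benzyl bromide, BrCc1ccccc1
Why: Williamson etherification; the hydroxyl that is hydrogen-bonded to the formyl group is the least nucleophilic and should stay free.

Step 2
Reactants: 2 2,4-bis(benzyloxy)-6-hydroxybenzaldehyde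
Product: 3 2,4-bis(benzyloxy)-3,5-dibromo-6-hydroxybenzaldehyde
Conditions: NBS (2.05 equiv), MeCN–CH2Cl2, 0 °C
Reagents that add atoms: N-bromosuccinimide, O=C1CCC(=O)N1Br
Why: Electrophilic aromatic bromination fills both free positions of the phloroglucinol ring (later C6 and C8) so that this ring cannot compete as a π-nucleophile in step 15; the bromines leave again in step 18.

Step 3
Reactants: 3 2,4-bis(benzyloxy)-3,5-dibromo-6-hydroxybenzaldehyde; 4 4-(benzyloxy)phenylmagnesium bromide
Product: 5 rac-3,5-bis(benzyloxy)-2-{[4-(benzyloxy)phenyl](hydroxy)methyl}-4,6-dibromophenol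
Conditions: 4 (2.2 equiv), THF, −78 → 0 °C; aq NH4Cl
Reagents that add atoms: none
Why: Grignard addition to the aldehyde after deprotonation of the phenol by the first equivalent; aryl Grignard reagents do not exchange with the aryl bromides at this temperature, and the carbinol centre is lost again in step 6.

Step 4
Reactants: 5 rac-3,5-bis(benzyloxy)-2-{[4-(benzyloxy)phenyl](hydroxy)methyl}-4,6-dibromophenol; 6 p-toluenesulfinic acid
Product: 7 rac-3,5-bis(benzyloxy)-2-{[4-(benzyloxy)phenyl](tosyl)methyl}-4,6-dibromophenol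
Conditions: 6 (1.2 equiv), CH2Cl2, rt
Reagents that add atoms: none
Why: SN1-type substitution of the strongly donor-stabilised benzhydrylic alcohol by the sulfinate gives the standard bench-stable precursor that releases an o-quinone methide with mild base.

Step 5
Reactants: 8 1-(benzyloxy)-4-iodobenzene; 9 but-3-enoic acid
Product: 10 (E)-4-[4-(benzyloxy)phenyl]but-3-enoic acid
Conditions: Pd(OAc)2 (cat.), P(o-tol)3, Et3N, MeCN, 80 °C
Reagents that add atoms: none
Why: Mizoroki–Heck arylation of the terminal alkene; β-hydride elimination towards the benzylic position should give the styrene-conjugated E β,γ-unsaturated acid.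

Step 6
Reactants: 10 (E)-4-[4-(benzyloxy)phenyl]but-3-enoic acid; 11 pivaloyl chloride; 7 rac-3,5-bis(benzyloxy)-2-{[4-(benzyloxy)phenyl](tosyl)methyl}-4,6-dibromophenol
Product: 14 (3R,4R)-5,7-bis(benzyloxy)-4-[4-(benzyloxy)phenyl]-3-{(E)-2-[4-(benzyloxy)phenyl]ethenyl}-6,8-dibromo-3,4-dihydro-2H-chromen-2-one (3,4-cis), via mixed anhydride 12 (not isolated), via o-quinone methide 13 (not isolated)
Conditions: 10, 11, iPr2NEt, CH2Cl2, 0 °C; then (2R,3S)-HyperBTM (10 mol %), 7, iPr2NEt, −40 °C
Reagents that add atoms: none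
Why: Isothiourea-catalysed Michael addition–lactonisation (formal [4+2]) of the C1-ammonium enolate from 12 with o-quinone methide 13 released from 7; the catalyst shields one enolate face and fixes C4 and C3 in one event, with the cis relationship typical of this annulation under kinetic control.

Step 7
Reactants: 14 (3R,4R)-cis E-styryl lactone
Product: 15 (3R,4R)-5,7-bis(benzyloxy)-4-[4-(benzyloxy)phenyl]-3-{(Z)-2-[4-(benzyloxy)phenyl]ethenyl}-6,8-dibromo-3,4-dihydro-2H-chromen-2-one (3,4-cis)
Conditions: fac-Ir(ppy)3 (1 mol %), degassed MeCN–CH2Cl2, blue LEDs, rt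
Reagents that add atoms: none
Why: Contra-thermodynamic E→Z isomerisation of a β-alkylstyrene by visible-light triplet energy transfer; the Z isomer is twisted out of conjugation by the branched allylic carbon, is no longer sensitised and should accumulate, and the base-free medium leaves C3 untouched.

Step 8
Reactants: 16 2,3,4-trihydroxybenzaldehyde
Product: 17 2,3,4-tris(benzyloxy)benzaldehyde
Conditions: BnBr (3.3 equiv), K2CO3, DMF, 60 °C
Reagents that add atoms: benzyl bromide, BrCc1ccccc1
Why: Exhaustive Williamson etherification.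

Step 9
Reactants: 17 2,3,4-tris(benzyloxy)benzaldehyde
Product: 19 2,3,4-tris(benzyloxy)phenol, via aryl formate 18 (not isolated)
Conditions: mCPBA, CH2Cl2, rt; then K2CO3 (cat.), MeOH
Reagents that add atoms: mCPBA, OOC(=O)c1cccc(Cl)c1
Why: Baeyer–Villiger oxidation of an electron-rich benzaldehyde (aryl migration) followed by methanolysis of the formate.

Step 10
Reactants: 19 2,3,4-tris(benzyloxy)phenol
Product: 20 1,2,3,4-tetrakis(benzyloxy)benzene
Conditions: BnBr, K2CO3, DMF, 60 °C
Reagents that add atoms: benzyl bromide, BrCc1ccccc1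
Why: Williamson etherification.

Step 11
Reactants: 20 1,2,3,4-tetrakis(benzyloxy)benzene
Product: 22 2,3,4,5-tetrakis(benzyloxy)benzaldehyde, via iminium chloride 21 (not isolated)
Conditions: POCl3, DMF, 70 °C; then ice–water
Reagents that add atoms: N,N-dimethylformamide, CN(C)C=O; water, O
Why: Vilsmeier–Haack formylation of a tetraalkoxybenzene; the two free positions are equivalent, so only one aldehyde can form.

Step 12
Reactants: 22 2,3,4,5-tetrakis(benzyloxy)benzaldehyde
Product: 24 2,3,4,5-tetrakis(benzyloxy)phenol, via aryl formate 23 (not isolated)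
Conditions: mCPBA, CH2Cl2, rt; then K2CO3 (cat.), MeOH, under Ar
Reagents that add atoms: mCPBA, OOC(=O)c1cccc(Cl)c1
Why: Second Baeyer–Villiger oxidation and formate methanolysis install the fifth oxygen next to the only remaining ring C–H.

Step 13
Reactants: 24 2,3,4,5-tetrakis(benzyloxy)phenol; 25 chloromethyl phenyl sulfide
Product: 26 1,2,3,4-tetrakis(benzyloxy)-5-[(phenylsulfanyl)methoxy]benzene
Conditions: K2CO3, NaI (cat.), DMF, 50 °C, under Ar
Reagents that add atoms: none
Why: Williamson O-alkylation with an α-chloro sulfide (phenylthiomethyl ether formation) brings in the carbon that becomes C2'.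

Step 14
Reactants: 26 1,2,3,4-tetrakis(benzyloxy)-5-[(phenylsulfanyl)methoxy]benzene
Product: 27 1,2,3,4-tetrakis(benzyloxy)-5-[(phenylsulfinyl)methoxy]benzene
Conditions: mCPBA (1.0 equiv), CH2Cl2, −78 → −40 °C
Reagents that add atoms: mCPBA, OOC(=O)c1cccc(Cl)c1
Why: Chemoselective sulfide-to-sulfoxide oxidation, much faster at low temperature than any attack on the fully etherified arene.

Step 15
Reactants: 27 1,2,3,4-tetrakis(benzyloxy)-5-[(phenylsulfinyl)methoxy]benzene; 15 (3R,4R)-cis Z-styryl lactone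
Product: 29 (3S,4R)-5,7-bis(benzyloxy)-4-[4-(benzyloxy)phenyl]-6,8-dibromo-3-{(3S,4R)-5,6,7,8-tetrakis(benzyloxy)-4-[4-(benzyloxy)phenyl]-2-(phenylsulfanyl)-3,4-dihydro-2H-chromen-3-yl}-3,4-dihydro-2H-chromen-2-one (both halves 3,4-cis), via thionium triflate 28 (not isolated)
Conditions: 27 (1.5 equiv), Tf2O (1.5 equiv), 2,6-di-tert-butyl-4-methylpyridine (DTBMP, 4 equiv), CH2Cl2, −78 °C; then 15, −78 → −30 °C; aq NaHCO3
Reagents that add atoms: none
Why: Proposed new method: Tf2O/DTBMP converts 27 by Pummerer activation into thionium ion 28, a cationic 2-oxadiene (C4a'=C8a'–O1'–C2'=S+), whose carbenium carbon C2' is attacked by the β-carbon C3' of the 4-benzyloxystyrene while the emerging 4-benzyloxybenzyl cation at C4' is captured by C4a', the only unsubstituted carbon of the pentaoxygenated ring, and loss of that ring proton to DTBMP rearomatises. The closest known reaction types are the oxa-Povarov reaction (aryl oxocarbenium ions plus styrenes give chromans) and the cationic polar [4+2] cycloaddition of α-thio carbocations with alkenes (thiochromans); new is that the carbenium carbon stands at the formate oxidation level and that the O-aryl and not the S-aryl ring must close, which five oxygen donors against none should secure. The single new ring (O1'–C2'–C3'–C4'–C4a'–C8a') closes as a formal inverse-electron-demand [4+2], in the stepwise limit as a six-membered Friedel–Crafts alkylation of the arene by the benzylic cation. C3' and C4' should come out cis because both bonds form on one face of the Z alkene (closure by the very electron-rich arene held over that face should outrun C3'–C4' rotation, and the peri 5'-OBn group favours the same isomer by forcing the C4' aryl group pseudo-axial with the bulky C3' substituent pseudo-equatorial). The face is chosen by C3: A(1,3) strain in the Z alkene locks H3 in the alkene plane, C4 with its pseudo-axial aryl group covers one face and the flat C2 carbonyl leaves the other open, which leads to 3'S,4'R, while C2' forms as an inconsequential epimer mixture that is erased in step 17. Chemoselectivity needs the alkene to be the best π-nucleophile of 15, which the bromines at C6 and C8 secure (no free position on that ring), regioselectivity follows from the 4-benzyloxy group that stabilises charge only at C4', and preforming 28 before 15 is added prevents attack at sulfur and self-alkylation of 27.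

Step 16
Reactants: 29 2'-phenylthio chroman–lactone
Product: 30 (3S,4R)-5,7-bis(benzyloxy)-4-[4-(benzyloxy)phenyl]-6,8-dibromo-3-{(3S,4R)-5,6,7,8-tetrakis(benzyloxy)-4-[4-(benzyloxy)phenyl]-2-hydroxy-3,4-dihydro-2H-chromen-3-yl}-3,4-dihydro-2H-chromen-2-one (lactol)
Conditions: HgCl2 (2 equiv), CaCO3, MeCN–H2O 4:1, 0 °C → rt
Reagents that add atoms: water, O
Why: Thiophilic metal-promoted hydrolysis of an O,S-acetal at buffered near-neutral pH, which leaves the lactone, the benzyl ethers and the α-stereocentres alone.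

Step 17
Reactants: 30 lactol
Product: 31 (3S,4R,3'S,4'R)-5,7,5',6',7',8'-hexakis(benzyloxy)-4,4'-bis[4-(benzyloxy)phenyl]-6,8-dibromo-3,3',4,4'-tetrahydro-[3,3'-bichromene]-2,2'-dione
Conditions: Dess–Martin periodinane, CH2Cl2, 0 °C
Reagents that add atoms: none
Why: Dess–Martin oxidation of a chroman-2-ol to the dihydrocoumarin under non-basic conditions, so that the kinetic cis centres C3' and C3 are not epimerised.

Step 18
Reactants: 31 protected dibromo bis-lactone
Product: 32 target, (3S,4R,3'S,4'R)-5,7,5',6',7',8'-hexahydroxy-4,4'-bis(4-hydroxyphenyl)-3,3',4,4'-tetrahydro-[3,3'-bichromene]-2,2'-dione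
Conditions: H2 (1 atm), 10% Pd/C, NaOAc (2.2 equiv), THF–AcOH 9:1, rt; work-up under Ar
Reagents that add atoms: none
Why: Catalytic hydrogenolysis cleaves the eight benzyl ethers and both aryl C–Br bonds in one operation in an acetate-buffered, alcohol-free medium that neither opens the lactones nor enolises C3/C3'.

## Compound list

1 | 2,4,6-trihydroxybenzaldehyde | O=Cc1c(O)cc(O)cc1O | starting material
2 | 2,4-bis(benzyloxy)-6-hydroxybenzaldehyde | O=Cc1c(O)cc(OCc2ccccc2)cc1OCc1ccccc1 | intermediate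
3 | 2,4-bis(benzyloxy)-3,5-dibromo-6-hydroxybenzaldehyde | O=Cc1c(O)c(Br)c(OCc2ccccc2)c(Br)c1OCc1ccccc1 | intermediate
4 | 4-(benzyloxy)phenylmagnesium bromide | Br[Mg]c1ccc(OCc2ccccc2)cc1 | starting material
5 | rac-3,5-bis(benzyloxy)-2-{[4-(benzyloxy)phenyl](hydroxy)methyl}-4,6-dibromophenol | OC(c1ccc(OCc2ccccc2)cc1)c1c(O)c(Br)c(OCc2ccccc2)c(Br)c1OCc1ccccc1 | intermediate
6 | p-toluenesulfinic acid | Cc1ccc(cc1)S(=O)O | starting material
7 | rac-3,5-bis(benzyloxy)-2-{[4-(benzyloxy)phenyl](tosyl)methyl}-4,6-dibromophenol | Cc1ccc(cc1)S(=O)(=O)C(c1ccc(OCc2ccccc2)cc1)c1c(O)c(Br)c(OCc2ccccc2)c(Br)c1OCc1ccccc1 | intermediate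
8 | 1-(benzyloxy)-4-iodobenzene | Ic1ccc(OCc2ccccc2)cc1 | starting material
9 | but-3-enoic acid | C=CCC(=O)O | starting material
10 | (E)-4-[4-(benzyloxy)phenyl]but-3-enoic acid | OC(=O)C/C=C/c1ccc(OCc2ccccc2)cc1 | intermediate
11 | pivaloyl chloride | CC(C)(C)C(=O)Cl | starting material
12 | (E)-4-[4-(benzyloxy)phenyl]but-3-enoic pivalic anhydride (not isolated) | CC(C)(C)C(=O)OC(=O)C/C=C/c1ccc(OCc2ccccc2)cc1 | intermediate
13 | 6-[4-(benzyloxy)benzylidene]-3,5-bis(benzyloxy)-2,4-dibromocyclohexa-2,4-dien-1-one (o-quinone methide, not isolated) | O=C1C(Br)=C(OCc2ccccc2)C(Br)=C(OCc2ccccc2)C1=Cc1ccc(OCc2ccccc2)cc1 | intermediate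
14 | (3R,4R)-cis-5,7-bis(benzyloxy)-4-[4-(benzyloxy)phenyl]-3-{(E)-2-[4-(benzyloxy)phenyl]ethenyl}-6,8-dibromochroman-2-one | O=C1Oc2c(Br)c(OCc3ccccc3)c(Br)c(OCc3ccccc3)c2[C@@H](c2ccc(OCc3ccccc3)cc2)[C@H]1/C=C/c1ccc(OCc2ccccc2)cc1 | intermediate
15 | (3R,4R)-cis-5,7-bis(benzyloxy)-4-[4-(benzyloxy)phenyl]-3-{(Z)-2-[4-(benzyloxy)phenyl]ethenyl}-6,8-dibromochroman-2-one | O=C1Oc2c(Br)c(OCc3ccccc3)c(Br)c(OCc3ccccc3)c2[C@@H](c2ccc(OCc3ccccc3)cc2)[C@H]1/C=C\c1ccc(OCc2ccccc2)cc1 | intermediate
16 | 2,3,4-trihydroxybenzaldehyde | O=Cc1ccc(O)c(O)c1O | starting material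
17 | 2,3,4-tris(benzyloxy)benzaldehyde | O=Cc1ccc(OCc2ccccc2)c(OCc2ccccc2)c1OCc1ccccc1 | intermediate
18 | 2,3,4-tris(benzyloxy)phenyl formate (not isolated) | O=COc1ccc(OCc2ccccc2)c(OCc2ccccc2)c1OCc1ccccc1 | intermediate
19 | 2,3,4-tris(benzyloxy)phenol | Oc1ccc(OCc2ccccc2)c(OCc2ccccc2)c1OCc1ccccc1 | intermediate
20 | 1,2,3,4-tetrakis(benzyloxy)benzene | c1cc(OCc2ccccc2)c(OCc2ccccc2)c(OCc2ccccc2)c1OCc1ccccc1 | intermediate
21 | N,N-dimethyl-[2,3,4,5-tetrakis(benzyloxy)benzylidene]iminium chloride (not isolated) | C[N+](C)=Cc1cc(OCc2ccccc2)c(OCc2ccccc2)c(OCc2ccccc2)c1OCc1ccccc1.[Cl-] | intermediate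
22 | 2,3,4,5-tetrakis(benzyloxy)benzaldehyde | O=Cc1cc(OCc2ccccc2)c(OCc2ccccc2)c(OCc2ccccc2)c1OCc1ccccc1 | intermediate
23 | 2,3,4,5-tetrakis(benzyloxy)phenyl formate (not isolated) | O=COc1cc(OCc2ccccc2)c(OCc2ccccc2)c(OCc2ccccc2)c1OCc1ccccc1 | intermediate
24 | 2,3,4,5-tetrakis(benzyloxy)phenol | Oc1cc(OCc2ccccc2)c(OCc2ccccc2)c(OCc2ccccc2)c1OCc1ccccc1 | intermediate
25 | chloromethyl phenyl sulfide | ClCSc1ccccc1 | starting material
26 | 1,2,3,4-tetrakis(benzyloxy)-5-[(phenylsulfanyl)methoxy]benzene | C(Oc1cc(OCc2ccccc2)c(OCc2ccccc2)c(OCc2ccccc2)c1OCc1ccccc1)Sc1ccccc1 | intermediate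
27 | 1,2,3,4-tetrakis(benzyloxy)-5-[(phenylsulfinyl)methoxy]benzene (racemic at sulfur) | O=S(COc1cc(OCc2ccccc2)c(OCc2ccccc2)c(OCc2ccccc2)c1OCc1ccccc1)c1ccccc1 | intermediate
28 | phenyl{[2,3,4,5-tetrakis(benzyloxy)phenoxy]methylidene}sulfonium triflate (not isolated) | C(Oc1cc(OCc2ccccc2)c(OCc2ccccc2)c(OCc2ccccc2)c1OCc1ccccc1)=[S+]c1ccccc1.[O-]S(=O)(=O)C(F)(F)F | intermediate
29 | (3S,4R,3'S,4'R) 2'-phenylthio chroman–lactone, C2' epimers | O=C1Oc2c(Br)c(OCc3ccccc3)c(Br)c(OCc3ccccc3)c2[C@@H](c2ccc(OCc3ccccc3)cc2)[C@H]1[C@H]1C(Sc2ccccc2)Oc2c(OCc3ccccc3)c(OCc3ccccc3)c(OCc3ccccc3)c(OCc3ccccc3)c2[C@H]1c1ccc(OCc2ccccc2)cc1 | intermediate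
30 | (3S,4R,3'S,4'R) 2'-hydroxy chroman–lactone (lactol, C2' epimers) | O=C1Oc2c(Br)c(OCc3ccccc3)c(Br)c(OCc3ccccc3)c2[C@@H](c2ccc(OCc3ccccc3)cc2)[C@H]1[C@H]1C(O)Oc2c(OCc3ccccc3)c(OCc3ccccc3)c(OCc3ccccc3)c(OCc3ccccc3)c2[C@H]1c1ccc(OCc2ccccc2)cc1 | intermediate
31 | (3S,4R,3'S,4'R) octa-O-benzyl-6,8-dibromo bis-lactone | O=C1Oc2c(Br)c(OCc3ccccc3)c(Br)c(OCc3ccccc3)c2[C@@H](c2ccc(OCc3ccccc3)cc2)[C@H]1[C@H]1C(=O)Oc2c(OCc3ccccc3)c(OCc3ccccc3)c(OCc3ccccc3)c(OCc3ccccc3)c2[C@H]1c1ccc(OCc2ccccc2)cc1 | intermediate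
32 | CNP0064734.1, (3S,4R,3'S,4'R)-5,7,5',6',7',8'-hexahydroxy-4,4'-bis(4-hydroxyphenyl)-3,3',4,4'-tetrahydro-[3,3'-bichromene]-2,2'-dione | O=C1Oc2cc(O)cc(O)c2[C@@H](c2ccc(O)cc2)[C@H]1[C@H]1C(=O)Oc2c(O)c(O)c(O)c(O)c2[C@H]1c1ccc(O)cc1 | target

## Step count and risks

Total step count: 18. Longest linear sequence: 11 steps (steps 8–18, from 2,3,4-trihydroxybenzaldehyde).

**Step 15 (Proposed new method).**
- Risk: the activated sulfoxide may fragment at the O–CH2–S unit instead of giving the thionium ion. The addition to the hindered, twisted Z alkene may be slow or reversible, so that the alkene isomerises. The benzylic cation may rotate before closure, so that the 3',4'-cis relationship erodes.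
- Fallback: this uses known chemistry only. It sets out from 14 and 24 and comes back at 31, so steps 7 and 13–17 are not needed.
- Vilsmeier–Haack formylation of the styrene of 14 at C3' should give the (E)-2-substituted cinnamaldehyde F1. Pinnick oxidation then gives the cinnamic acid F2.
- Steglich esterification (EDC, catalytic DMAP, 0 °C) with phenol 24 gives the aryl cinnamate F3.
- TFA in CH2Cl2 then effects the established intramolecular hydroarylation of an aryl cinnamate (Friedel–Crafts conjugate addition) to 31.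
- In F3 the C4' aryl group is again cis to C3, so the same A(1,3) control should choose the C4' face. Kinetic protonation of the resulting enol anti to the pseudo-axial aryl group should set C3' cis.

**Step 6.**
- Risk: facial control on the peri-substituted, donor-rich o-quinone methide may be low. The cis relationship may also be lost through base-mediated epimerisation of the doubly activated C3–H.
- Fallback: it sets out from 7 (with 10 and 11) and comes back at 14. Only C4 is asked of the catalyst.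
- The crude annulation product is equilibrated with a catalytic amidine base to the trans lactone F4.
- F4 is deprotonated with LiHMDS at −78 °C to the lithium dienolate F5. This is quenched with 2,6-di-tert-butyl-4-methylphenol.
- Substrate-controlled kinetic α-protonation anti to the pseudo-axial C4 aryl group should return the cis lactone 14.

**Step 16.**
- Risk: the lactol can open to the phenol–aldehyde, which allows epimerisation at C3' by enolisation. The intermediate oxocarbenium ion can also eliminate to a 4H-chromene.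
- Fallback: it sets out from 29 and comes back at 31, so that 30 and step 17 are bypassed.
- Hg(II)-promoted methanolysis (HgCl2, CaCO3, MeOH–CH2Cl2) gives the closed methyl acetal F6.
- F6 is oxidised directly to the lactone with mCPBA/BF3·OEt2 (peracid oxidation of a cyclic acetal). A free aldehyde is never present.

## Further compounds

F1 | step 15 | (E)-3-[4-(benzyloxy)phenyl]-2-{(3S,4R)-5,7-bis(benzyloxy)-4-[4-(benzyloxy)phenyl]-6,8-dibromo-2-oxochroman-3-yl}prop-2-enal | O=C1Oc2c(Br)c(OCc3ccccc3)c(Br)c(OCc3ccccc3)c2[C@@H](c2ccc(OCc3ccccc3)cc2)[C@H]1/C(C=O)=C\c1ccc(OCc2ccccc2)cc1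
F2 | step 15 | (E)-3-[4-(benzyloxy)phenyl]-2-{(3S,4R)-5,7-bis(benzyloxy)-4-[4-(benzyloxy)phenyl]-6,8-dibromo-2-oxochroman-3-yl}prop-2-enoic acid | O=C1Oc2c(Br)c(OCc3ccccc3)c(Br)c(OCc3ccccc3)c2[C@@H](c2ccc(OCc3ccccc3)cc2)[C@H]1/C(C(=O)O)=C\c1ccc(OCc2ccccc2)cc1
F3 | step 15 | 2,3,4,5-tetrakis(benzyloxy)phenyl ester of F2 | O=C1Oc2c(Br)c(OCc3ccccc3)c(Br)c(OCc3ccccc3)c2[C@@H](c2ccc(OCc3ccccc3)cc2)[C@H]1/C(C(=O)Oc2cc(OCc3ccccc3)c(OCc3ccccc3)c(OCc3ccccc3)c2OCc2ccccc2)=C\c1ccc(OCc2ccccc2)cc1
F4 | step 6 | (3S,4R)-trans epimer of 14 | O=C1Oc2c(Br)c(OCc3ccccc3)c(Br)c(OCc3ccccc3)c2[C@@H](c2ccc(OCc3ccccc3)cc2)[C@@H]1/C=C/c1ccc(OCc2ccccc2)cc1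
F5 | step 6 | lithium dienolate of F4 (4R) | [Li+].[O-]C1Oc2c(Br)c(OCc3ccccc3)c(Br)c(OCc3ccccc3)c2[C@@H](c2ccc(OCc3ccccc3)cc2)C=1/C=C/c1ccc(OCc2ccccc2)cc1
F6 | step 16 | (3S,4R,3'S,4'R) 2'-methoxy chroman–lactone (methyl acetal, C2' epimers) | O=C1Oc2c(Br)c(OCc3ccccc3)c(Br)c(OCc3ccccc3)c2[C@@H](c2ccc(OCc3ccccc3)cc2)[C@H]1[C@H]1C(OC)Oc2c(OCc3ccccc3)c(OCc3ccccc3)c(OCc3ccccc3)c(OCc3ccccc3)c2[C@H]1c1ccc(OCc2ccccc2)cc1
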